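(All runs are calculated for an exercise.)

The vessel is closed and stirred and holds a racemate, so the scale has a plain zero: a catalyst blind to handedness leaves an excess of nought however far it runs. You asked for a quick number on gamma and eta, and your hunch was that with catalyst and ligand equal the two end level.

in all of them: left-handed substrate 18 mM; right-handed substrate 18 mM; free catalyst 40 µM; added ligand 0.24 mM

|  | reagent | remark | time |
|---|---|---|---|
| alder | 5.9 mM | run made earlier |  |
| birch | 22 mM | run made earlier |  |
| gamma | 14.4 mM |  | 5.0 h |
| eta | 5.00 mM |  | 5.0 h |

- alder (time / h: right-handed substrate / %, left-handed substrate / %, left-handed product / %): 0.417: 52, 43, 1; 0.833: 48, 40, 6; 1.33: 45, 43, 6; 2.50: 46, 36, 9; 5.00: 42, 46, 10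
- birch (time / h: right-handed substrate / %, left-handed substrate / %, left-handed product / %): 0.417: 47, 34, 13; 0.833: 40, 29, 19; 1.33: 39, 32, 28; 2.50: 35, 19, 31; 5.00: 30, 16, 35

(readings scatter by 2 percentage points)

- free catalyst is single-handed; left-handed substrate and right-handed substrate are mirror images of each other, charged as a racemate, each of them at the stated concentration
- an excess is below zero if the other one leads

- which one finishes higher in excess of right-handed substrate over left-handed substrate among what is left of the two ("neither" within 2 percentage points) (gamma / eta / neither)
- excess of right-handed substrate over left-handed substrate among what is left of the two at the end, gamma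
- excess of right-handed substrate over left-handed substrate among what is left of the two at the end, eta

I read the last line of the birch run. Of its own charge, left-handed substrate kept 32.0% and right-handed substrate 60.0%. The ratio of the logarithms of these two fractions, the selectivity factor s, was a reading of 2.23.

I carried the tilt E, which is s minus one over s plus one, nought for a blind catalyst; here it came to 0.381. For small gaps, the excess stands to the fall in ln u, where u is the fraction of both substrates left, as the difference of the two logarithms stands to their sum. So I took the excess as E times minus ln u.

For u I treated reagent as the limiting reagent, one per substrate, and assumed it all used. That put u at 60.0% for gamma and 86.1% for eta, and my excesses at 19.5% and 5.70%. They stood apart by more than the margin, so I did not share your hunch.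

The forecast said gamma, with 19% (15% to 24%) for gamma and 6% (4% to 8.5%) for eta, holding that “Reagent is limiting, one per substrate”.

The flasks gave 18.8% for gamma and 5.71% for eta, so gamma finished higher.

    reagent + free catalyst + left-handed substrate → free catalyst + left-handed product (k = 650 /M²/s)
    reagent + free catalyst + right-handed substrate → free catalyst + right-handed product (k = 282 /M²/s)
    free catalyst + added ligand ⇌ idle complex, settled at all times (K = 3200 /M)
    free catalyst → spent catalyst (k = 8.76 × 10⁻⁶ /s)
    reagent ⇌ dormant form (K = 0.650, k = 3.21 × 10⁻⁴ /s)

A neighbour flask took eta's recipe with 12 mM of reagent. With all that reagent assumed used, as before, my u for it was 66.7%, so the same tilt gave 15.4%. That flask gave 15.1%, with left-handed substrate at 29.2% and right-handed product at 10.4% of the substrates charged, and 3.3% of its reagent charge still there, unbound.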